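**Retrosynthetic overview**
1. Target 37 comes from tetrabenzyl ether 36 by hydrogenolysis in the last step.
2. The pyran ring of chroman 1 is formed last: C4–C4a by intramolecular Friedel–Crafts closure of benzylic alcohol 34 (sets C4 trans to C3), and the O1–C2 ether by Mitsunobu reaction of diol 32 with 3-(benzyloxy)phenol.
3. The key C3–C4 bond of chroman 1 is an intermolecular Evans boron aldol between ring B arylacetyl imide 29 and aldehyde 21, which already carries chroman 2 (sets C3).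
4. Aldehyde 21 comes from vinyl-masked (R)-isoflavan 19; the pyran ring of chroman 2 is formed first, by Mitsunobu closure after Evans alkylation of imide 10 with benzyl bromide 14 (sets C3 of chroman 2).
5. Arenes: methyl 3,5-dihydroxyphenylacetate (middle ring), 4-(benzyloxy)-2-hydroxybenzaldehyde, 2,6-dimethoxyphenol (ring B) and 3-(benzyloxy)phenol.

Assumption: compounds 1, 8, 11, 22, 27 and 33 are bought, and benzyl is the only phenol protecting group carried to the end.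

**Route**

Step 1
Reactants: 1 methyl 2-(3,5-dihydroxyphenyl)acetate
Product: 3 methyl 2-(2-formyl-3,5-dihydroxyphenyl)acetate, via aryl iminium chloride 2 (not isolated)
Conditions: POCl3 (1.2 equiv), DMF (3 equiv), MeCN, 0 °C → rt; then H2O, 50 °C
Reagents that add atoms: N,N-dimethylformamide CN(C)C=O (formyl carbon); water O (formyl oxygen)
Why: Vilsmeier–Haack formylation of the resorcinol ring goes next to the side chain, para to one hydroxyl and ortho to the other (as with orcinol), and hydrolysis of the iminium salt frees the aldehyde.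

Step 2
Reactants: 3 methyl 2-(2-formyl-3,5-dihydroxyphenyl)acetate
Product: 4 methyl 2-[5-(benzyloxy)-2-formyl-3-hydroxyphenyl]acetate
Conditions: BnBr (1.05 equiv), NaHCO3, KI (cat.), MeCN, 70 °C
Reagents that add atoms: benzyl bromide BrCc1ccccc1
Why: Williamson etherification in which the 3-OH is held in a hydrogen bond to the formyl group, so the weak base alkylates only the more acidic 5-OH para to the aldehyde.

Step 3
Reactants: 4 methyl 2-[5-(benzyloxy)-2-formyl-3-hydroxyphenyl]acetate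
Product: 5 methyl 2-[5-(benzyloxy)-2-formyl-3-methoxyphenyl]acetate
Conditions: MeI, K2CO3, DMF, rt
Reagents that add atoms: iodomethane CI
Why: Williamson O-methylation of the remaining chelated phenol fixes OMe ortho and OBn para to the carbon that will carry C4 of chroman 1.

Step 4
Reactants: 5 methyl 2-[5-(benzyloxy)-2-formyl-3-methoxyphenyl]acetate
Product: 6 methyl 2-[5-(benzyloxy)-2-ethenyl-3-methoxyphenyl]acetate
Conditions: Ph3PCH3Br, KOtBu, THF, 0 °C (ylide preformed); then 5, 0 °C → rt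
Reagents that add atoms: methyltriphenylphosphonium bromide C[P+](c1ccccc1)(c1ccccc1)c1ccccc1.[Br-]
Why: Wittig methylenation masks the aldehyde as a styrene that tolerates the enolate, hydride and Mitsunobu steps that follow.

Step 5
Reactants: 6 methyl 2-[5-(benzyloxy)-2-ethenyl-3-methoxyphenyl]acetate
Product: 7 2-[5-(benzyloxy)-2-ethenyl-3-methoxyphenyl]acetic acid
Conditions: LiOH·H2O, THF/H2O 3:1, rt; then cold 1 M HCl to pH 3
Reagents that add atoms: lithium hydroxide [Li+].[OH-]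
Why: Ester saponification of an unhindered arylacetate, with a brief cold acidification that spares the styrene.

Step 6
Reactants: 7 2-[5-(benzyloxy)-2-ethenyl-3-methoxyphenyl]acetic acid; 8 (R)-4-benzyloxazolidin-2-one
Product: 10 (4R)-4-benzyl-3-{2-[5-(benzyloxy)-2-ethenyl-3-methoxyphenyl]acetyl}oxazolidin-2-one, via mixed pivalic anhydride 9 (not isolated)
Conditions: PivCl, Et3N, THF, −20 °C; then 8, LiCl, −20 °C → rt
Reagents that add atoms: none
Why: N-acylation of the oxazolidinone through the mixed anhydride, which is attacked at the less hindered arylacetyl carbonyl.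

Step 7
Reactants: 11 4-(benzyloxy)-2-hydroxybenzaldehyde
Product: 12 4-(benzyloxy)-2-(prop-2-en-1-yloxy)benzaldehyde
Conditions: allyl bromide, K2CO3, DMF, 50 °C
Reagents that add atoms: allyl bromide C=CCBr
Why: Williamson etherification installs an allyl group that is later removed under neutral conditions without touching the benzyl ethers.

Step 8
Reactants: 12 4-(benzyloxy)-2-(prop-2-en-1-yloxy)benzaldehyde
Product: 13 [4-(benzyloxy)-2-(prop-2-en-1-yloxy)phenyl]methanol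
Conditions: NaBH4, MeOH/THF, 0 °C
Reagents that add atoms: none
Why: Chemoselective borohydride reduction of the aldehyde.

Step 9
Reactants: 13 [4-(benzyloxy)-2-(prop-2-en-1-yloxy)phenyl]methanol
Product: 14 4-(benzyloxy)-1-(bromomethyl)-2-(prop-2-en-1-yloxy)benzene
Conditions: PBr3 (0.4 equiv), Et2O, 0 °C; cold aqueous NaHCO3 wash, crude bromide used at once
Reagents that add atoms: phosphorus tribromide BrP(Br)Br
Why: Bromide displacement of the phosphite ester of a very reactive benzylic alcohol, so the product is not stored.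

Step 10
Reactants: 10 (4R)-4-benzyl-3-{2-[5-(benzyloxy)-2-ethenyl-3-methoxyphenyl]acetyl}oxazolidin-2-one; 14 4-(benzyloxy)-1-(bromomethyl)-2-(prop-2-en-1-yloxy)benzene
Product: 16 (4R)-4-benzyl-3-[(2R)-2-[5-(benzyloxy)-2-ethenyl-3-methoxyphenyl]-3-[4-(benzyloxy)-2-(prop-2-en-1-yloxy)phenyl]propanoyl]oxazolidin-2-one, via sodium Z-enolate 15 (not isolated)
Conditions: NaN(SiMe3)2 (1.1 equiv), THF, −78 °C; then 14 (1.5 equiv), −78 → −40 °C; NH4Cl quench at −40 °C
Reagents that add atoms: none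
Why: Evans asymmetric alkylation in which the chelated sodium Z-enolate is attacked on the face opposite the benzyl group of the (R)-auxiliary, setting the 2R centre that becomes C3 of chroman 2.

Step 11
Reactants: 16 (4R)-4-benzyl-3-[(2R)-2-[5-(benzyloxy)-2-ethenyl-3-methoxyphenyl]-3-[4-(benzyloxy)-2-(prop-2-en-1-yloxy)phenyl]propanoyl]oxazolidin-2-one
Product: 17 (2R)-2-[5-(benzyloxy)-2-ethenyl-3-methoxyphenyl]-3-[4-(benzyloxy)-2-(prop-2-en-1-yloxy)phenyl]propan-1-ol
Conditions: LiBH4, MeOH (1.1 equiv), THF, 0 °C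
Reagents that add atoms: none
Why: Reductive cleavage of the N-acyl oxazolidinone at the exocyclic carbonyl gives the primary alcohol without touching the stereocentre, and the auxiliary is recovered.

Step 12
Reactants: 17 (2R)-2-[5-(benzyloxy)-2-ethenyl-3-methoxyphenyl]-3-[4-(benzyloxy)-2-(prop-2-en-1-yloxy)phenyl]propan-1-ol
Product: 18 5-(benzyloxy)-2-[(2R)-2-[5-(benzyloxy)-2-ethenyl-3-methoxyphenyl]-3-hydroxypropyl]phenol
Conditions: Pd(PPh3)4 (5 mol %), morpholine (5 equiv), THF, rt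
Reagents that add atoms: none
Why: Tsuji–Trost deallylation, in which zerovalent palladium ionises the allyl aryl ether and morpholine traps the allyl group, leaving benzyl ethers and the styrene intact.

Step 13
Reactants: 18 5-(benzyloxy)-2-[(2R)-2-[5-(benzyloxy)-2-ethenyl-3-methoxyphenyl]-3-hydroxypropyl]phenol
Product: 19 (3R)-7-(benzyloxy)-3-[5-(benzyloxy)-2-ethenyl-3-methoxyphenyl]chroman
Conditions: PPh3, DIAD, THF, 0 °C → rt
Reagents that add atoms: none
Why: Intramolecular Mitsunobu etherification closes the six-membered pyran ring at the primary carbon, so the stereocentre is not involved and the (R)-isoflavan results.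

Step 14
Reactants: 19 (3R)-7-(benzyloxy)-3-[5-(benzyloxy)-2-ethenyl-3-methoxyphenyl]chroman
Product: 21 4-(benzyloxy)-2-[(3R)-7-(benzyloxy)chroman-3-yl]-6-methoxybenzaldehyde, via vicinal diol 20 (not isolated)
Conditions: OsO4 (2 mol %), NaIO4 (4 equiv), 2,6-lutidine, dioxane/H2O 3:1, rt
Reagents that add atoms: osmium tetroxide O=[Os](=O)(=O)=O (delivers the oxygen); sodium periodate [Na+].[O-]I(=O)(=O)=O (re-oxidant and final oxygen source)
Why: Lemieux–Johnson dihydroxylation and glycol cleavage unmasks the aldehyde under near-neutral conditions.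

Step 15
Reactants: 22 2,6-dimethoxyphenol
Product: 23 2-(benzyloxy)-1,3-dimethoxybenzene
Conditions: BnBr, K2CO3, DMF, 60 °C
Reagents that add atoms: benzyl bromide BrCc1ccccc1
Why: Williamson benzylation of the hindered phenol proceeds cleanly in a dipolar aprotic solvent.

Step 16
Reactants: 23 2-(benzyloxy)-1,3-dimethoxybenzene
Product: 24 3-(benzyloxy)-1-bromo-2,4-dimethoxybenzene
Conditions: NBS (1.0 equiv), MeCN, 0 °C → rt
Reagents that add atoms: N-bromosuccinimide O=C1CCC(=O)N1Br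
Why: Electrophilic aromatic bromination goes para to one methoxy and ortho to the other, because the central benzyloxy group is twisted out of conjugation and does not direct to its para position.

Step 17
Reactants: 24 3-(benzyloxy)-1-bromo-2,4-dimethoxybenzene
Product: 25 tert-butyl 2-[3-(benzyloxy)-2,4-dimethoxyphenyl]acetate
Conditions: BrCH2CO2tBu (1.5 equiv), Zn dust (activated with Me3SiCl), THF, 40 °C, to give BrZnCH2CO2tBu; then 24, Pd2(dba)3 (1 mol %), XPhos (4 mol %), THF, 65 °C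
Reagents that add atoms: tert-butyl bromoacetate BrCC(=O)OC(C)(C)C
Why: Zinc insertion into the bromoacetate gives the Reformatsky reagent in the flask, and its Negishi-type cross-coupling (palladium-catalysed α-arylation of an ester zinc enolate) tolerates the electron-rich, ortho-substituted aryl bromide.

Step 18
Reactants: 25 tert-butyl 2-[3-(benzyloxy)-2,4-dimethoxyphenyl]acetate
Product: 26 2-[3-(benzyloxy)-2,4-dimethoxyphenyl]acetic acid
Conditions: TFA/CH2Cl2 1:3, 0 °C → rt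
Reagents that add atoms: none
Why: Acidolysis of the tert-butyl ester with loss of isobutene, under which aryl benzyl ethers are stable.

Step 19
Reactants: 26 2-[3-(benzyloxy)-2,4-dimethoxyphenyl]acetic acid; 27 (S)-4-benzyloxazolidin-2-one
Product: 29 (4S)-4-benzyl-3-{2-[3-(benzyloxy)-2,4-dimethoxyphenyl]acetyl}oxazolidin-2-one, via mixed pivalic anhydride 28 (not isolated)
Conditions: PivCl, Et3N, THF, −20 °C; then 27, LiCl, −20 °C → rt
Reagents that add atoms: none
Why: N-acylation of the oxazolidinone through the mixed anhydride, as in step 6.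

Step 20
Reactants: 29 (4S)-4-benzyl-3-{2-[3-(benzyloxy)-2,4-dimethoxyphenyl]acetyl}oxazolidin-2-one; 21 4-(benzyloxy)-2-[(3R)-7-(benzyloxy)chroman-3-yl]-6-methoxybenzaldehyde
Product: 31 (4S)-4-benzyl-3-[(2S,3S)-3-{4-(benzyloxy)-2-[(3R)-7-(benzyloxy)chroman-3-yl]-6-methoxyphenyl}-2-[3-(benzyloxy)-2,4-dimethoxyphenyl]-3-hydroxypropanoyl]oxazolidin-2-one, via dibutylboron Z-enolate 30 (not isolated)
Conditions: 29 (1.4 equiv), Bu2BOTf (1.5 equiv), iPr2NEt (1.7 equiv), CH2Cl2, 0 °C; then 21, −78 → 0 °C; pH 7 buffer, MeOH, 30% H2O2, 0 °C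
Reagents that add atoms: none
Why: Evans syn-aldol through the boron Z-enolate and a Zimmerman–Traxler chair with the auxiliary carbonyl turned away, so the (S)-auxiliary sets the 2S centre (C3 of chroman 1, R there) together with the 3S carbinol that is consumed in step 23.

Step 21
Reactants: 31 (4S)-4-benzyl-3-[(2S,3S)-3-{4-(benzyloxy)-2-[(3R)-7-(benzyloxy)chroman-3-yl]-6-methoxyphenyl}-2-[3-(benzyloxy)-2,4-dimethoxyphenyl]-3-hydroxypropanoyl]oxazolidin-2-one
Product: 32 (1S,2R)-1-{4-(benzyloxy)-2-[(3R)-7-(benzyloxy)chroman-3-yl]-6-methoxyphenyl}-2-[3-(benzyloxy)-2,4-dimethoxyphenyl]propane-1,3-diol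
Conditions: LiBH4, MeOH (1.1 equiv), THF, 0 °C
Reagents that add atoms: none
Why: Reductive removal of the auxiliary is faster than retro-aldol at 0 °C and removes the acidic α-hydrogen, which secures the C2 configuration.

Step 22
Reactants: 32 (1S,2R)-1-{4-(benzyloxy)-2-[(3R)-7-(benzyloxy)chroman-3-yl]-6-methoxyphenyl}-2-[3-(benzyloxy)-2,4-dimethoxyphenyl]propane-1,3-diol; 33 3-(benzyloxy)phenol
Product: 34 (1S,2R)-3-[3-(benzyloxy)phenoxy]-1-{4-(benzyloxy)-2-[(3R)-7-(benzyloxy)chroman-3-yl]-6-methoxyphenyl}-2-[3-(benzyloxy)-2,4-dimethoxyphenyl]propan-1-ol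
Conditions: 33 (1.3 equiv), PPh3 (1.2 equiv), DIAD (1.2 equiv), THF/toluene, 0 °C → rt
Reagents that add atoms: none
Why: Mitsunobu etherification selects the primary alcohol over the secondary carbinol, which is flanked by a doubly ortho-substituted arene, and fixes the future O1–C2 bond regiochemically.

Step 23
Reactants: 34 (1S,2R)-3-[3-(benzyloxy)phenoxy]-1-{4-(benzyloxy)-2-[(3R)-7-(benzyloxy)chroman-3-yl]-6-methoxyphenyl}-2-[3-(benzyloxy)-2,4-dimethoxyphenyl]propan-1-ol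
Product: 36 (3R,4S)-7-(benzyloxy)-4-{4-(benzyloxy)-2-[(3R)-7-(benzyloxy)chroman-3-yl]-6-methoxyphenyl}-3-[3-(benzyloxy)-2,4-dimethoxyphenyl]chroman, via benzylic carbocation 35 (not isolated)
Conditions: BF3·OEt2 (0.3 equiv), 4 Å MS, CH2Cl2, −40 → 0 °C
Reagents that add atoms: none
Why: Intramolecular Friedel–Crafts alkylation in which the cation, stabilised by ortho-OMe and para-OBn, is captured para to OBn of the tethered aryl ether from the face anti to the ring B aryl (H-eclipsed A(1,3) conformer, diequatorial chair), giving the trans 4S centre.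

Step 24
Reactants: 36 (3R,4S)-7-(benzyloxy)-4-{4-(benzyloxy)-2-[(3R)-7-(benzyloxy)chroman-3-yl]-6-methoxyphenyl}-3-[3-(benzyloxy)-2,4-dimethoxyphenyl]chroman
Product: 37 (3R,4S)-4-{4-hydroxy-2-[(3R)-7-hydroxychroman-3-yl]-6-methoxyphenyl}-3-(3-hydroxy-2,4-dimethoxyphenyl)chroman-7-ol
Conditions: H2 (1 atm), 10% Pd/C, EtOAc/MeOH 1:1, rt
Reagents that add atoms: none
Why: Hydrogenolysis cleaves the four O-benzyl ethers while the methyl ethers, the chroman C–O bonds and the triaryl-substituted C–C bonds are inert.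

**Compound list**
1 | methyl 2-(3,5-dihydroxyphenyl)acetate | COC(=O)Cc1cc(O)cc(O)c1 | starting material
2 | [2,4-dihydroxy-6-(2-methoxy-2-oxoethyl)benzylidene]dimethyliminium chloride | COC(=O)Cc1cc(O)cc(O)c1C=[N+](C)C.[Cl-] | intermediate (not isolated)
3 | methyl 2-(2-formyl-3,5-dihydroxyphenyl)acetate | COC(=O)Cc1cc(O)cc(O)c1C=O | intermediate
4 | methyl 2-[5-(benzyloxy)-2-formyl-3-hydroxyphenyl]acetate | COC(=O)Cc1cc(OCc2ccccc2)cc(O)c1C=O | intermediate
5 | methyl 2-[5-(benzyloxy)-2-formyl-3-methoxyphenyl]acetate | COC(=O)Cc1cc(OCc2ccccc2)cc(OC)c1C=O | intermediate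
6 | methyl 2-[5-(benzyloxy)-2-ethenyl-3-methoxyphenyl]acetate | COC(=O)Cc1cc(OCc2ccccc2)cc(OC)c1C=C | intermediate
7 | 2-[5-(benzyloxy)-2-ethenyl-3-methoxyphenyl]acetic acid | OC(=O)Cc1cc(OCc2ccccc2)cc(OC)c1C=C | intermediate
8 | (R)-4-benzyloxazolidin-2-one | O=C1N[C@H](Cc2ccccc2)CO1 | starting material
9 | 2-[5-(benzyloxy)-2-ethenyl-3-methoxyphenyl]acetic pivalic anhydride | CC(C)(C)C(=O)OC(=O)Cc1cc(OCc2ccccc2)cc(OC)c1C=C | intermediate (not isolated)
10 | (4R)-4-benzyl-3-{2-[5-(benzyloxy)-2-ethenyl-3-methoxyphenyl]acetyl}oxazolidin-2-one | O=C1OC[C@@H](Cc2ccccc2)N1C(=O)Cc1cc(OCc2ccccc2)cc(OC)c1C=C | intermediate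
11 | 4-(benzyloxy)-2-hydroxybenzaldehyde | O=Cc1ccc(OCc2ccccc2)cc1O | starting material
12 | 4-(benzyloxy)-2-(prop-2-en-1-yloxy)benzaldehyde | O=Cc1ccc(OCc2ccccc2)cc1OCC=C | intermediate
13 | [4-(benzyloxy)-2-(prop-2-en-1-yloxy)phenyl]methanol | OCc1ccc(OCc2ccccc2)cc1OCC=C | intermediate
14 | 4-(benzyloxy)-1-(bromomethyl)-2-(prop-2-en-1-yloxy)benzene | BrCc1ccc(OCc2ccccc2)cc1OCC=C | intermediate
15 | sodium (Z)-enolate of imide 10 | [Na+].[O-]/C(=C\c1cc(OCc2ccccc2)cc(OC)c1C=C)N1[C@H](Cc2ccccc2)COC1=O | intermediate (not isolated)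
16 | (4R)-4-benzyl-3-[(2R)-2-[5-(benzyloxy)-2-ethenyl-3-methoxyphenyl]-3-[4-(benzyloxy)-2-(prop-2-en-1-yloxy)phenyl]propanoyl]oxazolidin-2-one | O=C1OC[C@@H](Cc2ccccc2)N1C(=O)[C@H](Cc1ccc(OCc2ccccc2)cc1OCC=C)c1cc(OCc2ccccc2)cc(OC)c1C=C | intermediate
17 | (2R)-2-[5-(benzyloxy)-2-ethenyl-3-methoxyphenyl]-3-[4-(benzyloxy)-2-(prop-2-en-1-yloxy)phenyl]propan-1-ol | OC[C@H](Cc1ccc(OCc2ccccc2)cc1OCC=C)c1cc(OCc2ccccc2)cc(OC)c1C=C | intermediate
18 | 5-(benzyloxy)-2-[(2R)-2-[5-(benzyloxy)-2-ethenyl-3-methoxyphenyl]-3-hydroxypropyl]phenol | OC[C@H](Cc1ccc(OCc2ccccc2)cc1O)c1cc(OCc2ccccc2)cc(OC)c1C=C | intermediate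
19 | (3R)-7-(benzyloxy)-3-[5-(benzyloxy)-2-ethenyl-3-methoxyphenyl]chroman | C=Cc1c(OC)cc(OCc2ccccc2)cc1[C@@H]1COc2cc(OCc3ccccc3)ccc2C1 | intermediate
20 | 1-{4-(benzyloxy)-2-[(3R)-7-(benzyloxy)chroman-3-yl]-6-methoxyphenyl}ethane-1,2-diol (both carbinol epimers) | OCC(O)c1c(OC)cc(OCc2ccccc2)cc1[C@@H]1COc2cc(OCc3ccccc3)ccc2C1 | intermediate (not isolated)
21 | 4-(benzyloxy)-2-[(3R)-7-(benzyloxy)chroman-3-yl]-6-methoxybenzaldehyde | O=Cc1c(OC)cc(OCc2ccccc2)cc1[C@@H]1COc2cc(OCc3ccccc3)ccc2C1 | intermediate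
22 | 2,6-dimethoxyphenol | COc1cccc(OC)c1O | starting material
23 | 2-(benzyloxy)-1,3-dimethoxybenzene | COc1cccc(OC)c1OCc1ccccc1 | intermediate
24 | 3-(benzyloxy)-1-bromo-2,4-dimethoxybenzene | COc1ccc(Br)c(OC)c1OCc1ccccc1 | intermediate
25 | tert-butyl 2-[3-(benzyloxy)-2,4-dimethoxyphenyl]acetate | COc1ccc(CC(=O)OC(C)(C)C)c(OC)c1OCc1ccccc1 | intermediate
26 | 2-[3-(benzyloxy)-2,4-dimethoxyphenyl]acetic acid | COc1ccc(CC(=O)O)c(OC)c1OCc1ccccc1 | intermediate
27 | (S)-4-benzyloxazolidin-2-one | O=C1N[C@@H](Cc2ccccc2)CO1 | starting material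
28 | 2-[3-(benzyloxy)-2,4-dimethoxyphenyl]acetic pivalic anhydride | COc1ccc(CC(=O)OC(=O)C(C)(C)C)c(OC)c1OCc1ccccc1 | intermediate (not isolated)
29 | (4S)-4-benzyl-3-{2-[3-(benzyloxy)-2,4-dimethoxyphenyl]acetyl}oxazolidin-2-one | O=C1OC[C@H](Cc2ccccc2)N1C(=O)Cc1ccc(OC)c(OCc2ccccc2)c1OC | intermediate
30 | dibutylboron (Z)-enolate of imide 29 | CCCCB(CCCC)O/C(=C\c1ccc(OC)c(OCc2ccccc2)c1OC)N1[C@@H](Cc2ccccc2)COC1=O | intermediate (not isolated)
31 | (4S)-4-benzyl-3-[(2S,3S)-3-{4-(benzyloxy)-2-[(3R)-7-(benzyloxy)chroman-3-yl]-6-methoxyphenyl}-2-[3-(benzyloxy)-2,4-dimethoxyphenyl]-3-hydroxypropanoyl]oxazolidin-2-one | O=C1OC[C@H](Cc2ccccc2)N1C(=O)[C@H]([C@H](O)c1c(OC)cc(OCc2ccccc2)cc1[C@@H]1COc2cc(OCc3ccccc3)ccc2C1)c1ccc(OC)c(OCc2ccccc2)c1OC | intermediate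
32 | (1S,2R)-1-{4-(benzyloxy)-2-[(3R)-7-(benzyloxy)chroman-3-yl]-6-methoxyphenyl}-2-[3-(benzyloxy)-2,4-dimethoxyphenyl]propane-1,3-diol | OC[C@H]([C@H](O)c1c(OC)cc(OCc2ccccc2)cc1[C@@H]1COc2cc(OCc3ccccc3)ccc2C1)c1ccc(OC)c(OCc2ccccc2)c1OC | intermediate
33 | 3-(benzyloxy)phenol | Oc1cccc(OCc2ccccc2)c1 | starting material
34 | (1S,2R)-3-[3-(benzyloxy)phenoxy]-1-{4-(benzyloxy)-2-[(3R)-7-(benzyloxy)chroman-3-yl]-6-methoxyphenyl}-2-[3-(benzyloxy)-2,4-dimethoxyphenyl]propan-1-ol | c1ccccc1COc1cccc(OC[C@H]([C@H](O)c2c(OC)cc(OCc3ccccc3)cc2[C@@H]2COc3cc(OCc4ccccc4)ccc3C2)c2ccc(OC)c(OCc3ccccc3)c2OC)c1 | intermediate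
35 | C1 benzylic carbocation derived from 34 by loss of hydroxide | c1ccccc1COc1cccc(OC[C@H]([CH+]c2c(OC)cc(OCc3ccccc3)cc2[C@@H]2COc3cc(OCc4ccccc4)ccc3C2)c2ccc(OC)c(OCc3ccccc3)c2OC)c1 | intermediate (not isolated)
36 | (3R,4S)-7-(benzyloxy)-4-{4-(benzyloxy)-2-[(3R)-7-(benzyloxy)chroman-3-yl]-6-methoxyphenyl}-3-[3-(benzyloxy)-2,4-dimethoxyphenyl]chroman | COc1ccc([C@@H]2COc3cc(OCc4ccccc4)ccc3[C@H]2c2c(OC)cc(OCc3ccccc3)cc2[C@@H]2COc3cc(OCc4ccccc4)ccc3C2)c(OC)c1OCc1ccccc1 | intermediate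
37 | (3R,4S)-4-{4-hydroxy-2-[(3R)-7-hydroxychroman-3-yl]-6-methoxyphenyl}-3-(3-hydroxy-2,4-dimethoxyphenyl)chroman-7-ol | COc1ccc([C@@H]2COc3cc(O)ccc3[C@H]2c2c(OC)cc(O)cc2[C@@H]2COc3cc(O)ccc3C2)c(OC)c1O | target

**Totals**
Total step count: 24. Longest linear sequence: 16 steps (1–6, 10–14, 20–24) from compound 1.

**Three steps most likely to fail**

Step 20 (aldol on a doubly ortho-substituted, electron-rich aldehyde; slow addition or retro-aldol). The fallback sets out from aldehyde 21 and acid 26 and comes back at 36. The same C–C bond is made by adding a chelated titanium enolate to an oxocarbenium ion in an open transition state, which is less sensitive to the ortho substituents. Aldehyde 21 is treated with HC(OMe)3 and catalytic pyridinium p-toluenesulfonate in MeOH to give (3R)-7-(benzyloxy)-3-[5-(benzyloxy)-2-(dimethoxymethyl)-3-methoxyphenyl]chroman F1. Acid 26 is joined through anhydride 28 to the (R)-auxiliary 8, as in step 19, to give (4R)-4-benzyl-3-{2-[3-(benzyloxy)-2,4-dimethoxyphenyl]acetyl}oxazolidin-2-one F2. The enantiomeric auxiliary is needed because a chelated enolate reacts with the facial sense of an alkylation, opposite to the boron aldol. Enolisation of F2 with TiCl4/iPr2NEt in CH2Cl2 at −78 °C and addition of F1 with BF3·OEt2 gives the (2S,3R)-3-methoxy imide F3; the configuration at the methoxy carbon is irrelevant because it is lost later. LiBH4 gives the (2R,3R)-3-methoxypropan-1-ol F4, and Mitsunobu reaction with 33 gives the (1R,2R)-1-methoxy-3-aryloxypropane F5, now without any competing hydroxyl. BF3·OEt2 ionises the benzylic methyl ether of F5 to cation 35, which closes to 36.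

Step 23 (cationic ring closure; E1 loss of the C3 hydrogen would erase that centre, and the trans:cis ratio is substrate-dependent). The fallback sets out from diol 32 and comes back at target 37. The order of bond formation around chroman 1 is inverted, so that the C4–aryl bond is made intermolecularly and the pyran ring is closed at oxygen. Diol 32 is ionised with catalytic TsOH in hexafluoroisopropanol at 0 °C in the presence of excess resorcinol. Resorcinol is symmetric, so C-alkylation at its C4 is regiochemically unambiguous, and the same H-eclipsed A(1,3) model places it anti to the ring B aryl. This gives 4-[(1S,2R)-1-{4-(benzyloxy)-2-[(3R)-7-(benzyloxy)chroman-3-yl]-6-methoxyphenyl}-2-[3-(benzyloxy)-2,4-dimethoxyphenyl]-3-hydroxypropyl]benzene-1,3-diol F6. Intramolecular Mitsunobu reaction (PPh3, DIAD, dilute THF) between the ortho phenol and the primary alcohol gives (3R,4S)-4-{4-(benzyloxy)-2-[(3R)-7-(benzyloxy)chroman-3-yl]-6-methoxyphenyl}-3-[3-(benzyloxy)-2,4-dimethoxyphenyl]chroman-7-ol F7. Its three benzyl ethers are removed as in step 24 to reach 37.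

Step 10 (the 2,4-dialkoxybenzyl bromide 14 ionises and polymerises easily and may decompose faster than it alkylates). The fallback sets out from imide 10 and comes back at 19. The pyran oxygen is introduced by C–O coupling instead of Mitsunobu, which allows a stable electrophile. Commercial 2-bromo-4-hydroxybenzaldehyde is benzylated (BnBr, K2CO3, DMF) to 4-(benzyloxy)-2-bromobenzaldehyde F8, reduced with NaBH4 to [4-(benzyloxy)-2-bromophenyl]methanol F9 and converted with PBr3 to 4-(benzyloxy)-2-bromo-1-(bromomethyl)benzene F10, whose ortho bromine damps ionisation. F10 alkylates the sodium enolate 15 to give (4R)-4-benzyl-3-[(2R)-3-[4-(benzyloxy)-2-bromophenyl]-2-[5-(benzyloxy)-2-ethenyl-3-methoxyphenyl]propanoyl]oxazolidin-2-one F11. LiBH4 gives (2R)-3-[4-(benzyloxy)-2-bromophenyl]-2-[5-(benzyloxy)-2-ethenyl-3-methoxyphenyl]propan-1-ol F12. Intramolecular Ullmann-type etherification (CuI, 3,4,7,8-tetramethyl-1,10-phenanthroline, Cs2CO3, toluene, 110 °C; copper is chosen to avoid Heck reaction of the styrene) closes the ring to 19.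

**Further compounds**
F1 | step 20 | (3R)-7-(benzyloxy)-3-[5-(benzyloxy)-2-(dimethoxymethyl)-3-methoxyphenyl]chroman | COC(OC)c1c(OC)cc(OCc2ccccc2)cc1[C@@H]1COc2cc(OCc3ccccc3)ccc2C1
F2 | step 20 | (4R)-4-benzyl-3-{2-[3-(benzyloxy)-2,4-dimethoxyphenyl]acetyl}oxazolidin-2-one | O=C1OC[C@@H](Cc2ccccc2)N1C(=O)Cc1ccc(OC)c(OCc2ccccc2)c1OC
F3 | step 20 | (4R)-4-benzyl-3-[(2S,3R)-3-{4-(benzyloxy)-2-[(3R)-7-(benzyloxy)chroman-3-yl]-6-methoxyphenyl}-2-[3-(benzyloxy)-2,4-dimethoxyphenyl]-3-methoxypropanoyl]oxazolidin-2-one | O=C1OC[C@@H](Cc2ccccc2)N1C(=O)[C@H]([C@@H](OC)c1c(OC)cc(OCc2ccccc2)cc1[C@@H]1COc2cc(OCc3ccccc3)ccc2C1)c1ccc(OC)c(OCc2ccccc2)c1OC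
F4 | step 20 | (2R,3R)-3-{4-(benzyloxy)-2-[(3R)-7-(benzyloxy)chroman-3-yl]-6-methoxyphenyl}-2-[3-(benzyloxy)-2,4-dimethoxyphenyl]-3-methoxypropan-1-ol | OC[C@H]([C@@H](OC)c1c(OC)cc(OCc2ccccc2)cc1[C@@H]1COc2cc(OCc3ccccc3)ccc2C1)c1ccc(OC)c(OCc2ccccc2)c1OC
F5 | step 20 | (3R)-7-(benzyloxy)-3-{5-(benzyloxy)-2-[(1R,2R)-3-[3-(benzyloxy)phenoxy]-2-[3-(benzyloxy)-2,4-dimethoxyphenyl]-1-methoxypropyl]-3-methoxyphenyl}chroman | c1ccccc1COc1cccc(OC[C@H]([C@@H](OC)c2c(OC)cc(OCc3ccccc3)cc2[C@@H]2COc3cc(OCc4ccccc4)ccc3C2)c2ccc(OC)c(OCc3ccccc3)c2OC)c1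
F6 | step 23 | 4-[(1S,2R)-1-{4-(benzyloxy)-2-[(3R)-7-(benzyloxy)chroman-3-yl]-6-methoxyphenyl}-2-[3-(benzyloxy)-2,4-dimethoxyphenyl]-3-hydroxypropyl]benzene-1,3-diol | OC[C@H]([C@@H](c1ccc(O)cc1O)c1c(OC)cc(OCc2ccccc2)cc1[C@@H]1COc2cc(OCc3ccccc3)ccc2C1)c1ccc(OC)c(OCc2ccccc2)c1OC
F7 | step 23 | (3R,4S)-4-{4-(benzyloxy)-2-[(3R)-7-(benzyloxy)chroman-3-yl]-6-methoxyphenyl}-3-[3-(benzyloxy)-2,4-dimethoxyphenyl]chroman-7-ol | COc1ccc([C@@H]2COc3cc(O)ccc3[C@H]2c2c(OC)cc(OCc3ccccc3)cc2[C@@H]2COc3cc(OCc4ccccc4)ccc3C2)c(OC)c1OCc1ccccc1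
F8 | step 10 | 4-(benzyloxy)-2-bromobenzaldehyde | O=Cc1ccc(OCc2ccccc2)cc1Br
F9 | step 10 | [4-(benzyloxy)-2-bromophenyl]methanol | OCc1ccc(OCc2ccccc2)cc1Br
F10 | step 10 | 4-(benzyloxy)-2-bromo-1-(bromomethyl)benzene | BrCc1ccc(OCc2ccccc2)cc1Br
F11 | step 10 | (4R)-4-benzyl-3-[(2R)-3-[4-(benzyloxy)-2-bromophenyl]-2-[5-(benzyloxy)-2-ethenyl-3-methoxyphenyl]propanoyl]oxazolidin-2-one | O=C1OC[C@@H](Cc2ccccc2)N1C(=O)[C@H](Cc1ccc(OCc2ccccc2)cc1Br)c1cc(OCc2ccccc2)cc(OC)c1C=C
F12 | step 10 | (2R)-3-[4-(benzyloxy)-2-bromophenyl]-2-[5-(benzyloxy)-2-ethenyl-3-methoxyphenyl]propan-1-ol | OC[C@H](Cc1ccc(OCc2ccccc2)cc1Br)c1cc(OCc2ccccc2)cc(OC)c1C=C
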